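**Plan**

- Feature used: ring B of unit 2 is a benzene ring substituted only at C1' (chromone C2) and C4' (ether oxygen). C3'–C6' with the oxygen on C4' map onto a 2-aryloxybuta-1,3-diene, and C1'–C2' onto a terminal alkyne on chromone C2.
- Retrosynthetic cuts, in order: the four O–benzyl bonds; the pyranone of unit 1 at C1'–C2, C2–C3 and O1–C2 (aryl bromide + CO + o-hydroxyacetophenone); ring B of unit 2 at C1'–C6' and C2'–C3'; the enol-ether C=CH2 of the diene and the terminal alkyne carbon of the dienophile.
- Forward order: the pyranone of unit 2 is made first from benzylated phloroacetophenone and its C2 methyl group is turned into ethynyl. The diene comes from the acrylate of 5-bromo-2-methoxyphenol. A cobalt-catalysed (4+2) union with DDQ dehydrogenation then creates ring B of unit 2, carbonylative annulation builds the pyranone of unit 1, and hydrogenolysis ends the route.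
- The diaryl ether C4'–O bond is never made by an aryl ether coupling: it begins as the ester C–O bond of the aryl acrylate.
- Stereochemistry: the target has no stereocentre; the two CH2 carbons of the cycloadduct are flattened on dehydrogenation.

Key step: step 7

Remark: flavone numbering is used (O1, C2, C3, C4, C4a–C8a, ring B primed); unit 1 is the flavone whose ring B bears the methoxy group, unit 2 the one joined through C4'.

**Route**

Step 1
Reactants: 1 5-bromo-2-methoxyphenol; 2 acryloyl chloride
Product: 3 5-bromo-2-methoxyphenyl prop-2-enoate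
Conditions: Et3N (1.5 equiv), CH2Cl2, 0 °C
Reagents that add atoms: none
Why: O-acylation of a phenol by an acid chloride with an amine base (esterification) is routine, and the low temperature keeps the acrylate from polymerising.

Step 2
Reactants: 3 5-bromo-2-methoxyphenyl prop-2-enoate
Product: 4 4-bromo-2-(buta-1,3-dien-2-yloxy)-1-methoxybenzene
Conditions: Cp2TiMe2 (2.5 equiv), trace BHT, toluene, 65 °C, dark; filtration through basic alumina
Reagents that add atoms: dimethyltitanocene (Cp2TiMe2), C[Ti](C)(C1C=CC=C1)C1C=CC=C1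
Why: Petasis methylenation, in which Cp2TiMe2 loses methane to give the titanocene methylidene that adds across the ester C=O and fragments to the enol ether and oxotitanocene; aryl esters are good substrates and the neutral, aluminium-free medium should spare the acid-labile dienyl ether and the aryl bromide.

Step 3
Reactants: 5 1-(2,4,6-trihydroxyphenyl)ethanone
Product: 6 1-[2,4-bis(benzyloxy)-6-hydroxyphenyl]ethanone
Conditions: BnBr (2.1 equiv), K2CO3 (2.2 equiv), DMF, 0 °C to rt
Reagents that add atoms: benzyl bromide, BrCc1ccccc1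
Why: Williamson etherification takes the para hydroxyl and one ortho hydroxyl, while the remaining ortho hydroxyl is hydrogen-bonded to the ketone, is the least nucleophilic and should stay free.

Step 4
Reactants: 6 1-[2,4-bis(benzyloxy)-6-hydroxyphenyl]ethanone
Product: 8 5,7-bis(benzyloxy)-2-methyl-4H-chromen-4-one, via β-diketone 7 (not isolated)
Conditions: NaH (4 equiv), EtOAc (5 equiv), THF, 65 °C; aq. HCl quench; then conc. HCl (cat.), MeOH, 50 °C
Reagents that add atoms: ethyl acetate, CCOC(C)=O
Why: Claisen condensation of the ketone enolate with ethyl acetate (any O-acetate converges by Baker–Venkataraman shift) gives the β-diketone, and acid-catalysed cyclodehydration of the phenol onto the distal carbonyl closes the pyranone under conditions that leave benzyl ethers intact.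

Step 5
Reactants: 8 5,7-bis(benzyloxy)-2-methyl-4H-chromen-4-one
Product: 9 5,7-bis(benzyloxy)-4-oxo-4H-chromene-2-carbaldehyde
Conditions: SeO2 (1.5 equiv), 1,4-dioxane, 100 °C
Reagents that add atoms: selenium dioxide, O=[Se]=O
Why: Riley oxidation, since the C2 methyl group is the vinylogous α-position of the pyranone carbonyl and 2-methylchromones are oxidised by SeO2 (ene reaction, then [2,3]-shift) to the 2-carbaldehydes without touching benzyl ethers.

Step 6
Reactants: 9 5,7-bis(benzyloxy)-4-oxo-4H-chromene-2-carbaldehyde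
Product: 10 5,7-bis(benzyloxy)-2-ethynyl-4H-chromen-4-one
Conditions: dimethyl (1-diazo-2-oxopropyl)phosphonate (1.3 equiv), K2CO3 (2 equiv), MeOH/THF, 0 °C to rt
Reagents that add atoms: dimethyl (1-diazo-2-oxopropyl)phosphonate, CC(=O)C(=[N+]=[N-])P(=O)(OC)OC
Why: Ohira–Bestmann (Seyferth–Gilbert) homologation, in which methanolysis frees the diazomethylphosphonate anion that adds to the aldehyde, expels dimethyl phosphate and loses N2 with 1,2-hydrogen shift to the terminal alkyne; carbonate in methanol at 0 °C is mild enough for the pyranone.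

Step 7
Reactants: 4 4-bromo-2-(buta-1,3-dien-2-yloxy)-1-methoxybenzene (1.5 equiv); 10 5,7-bis(benzyloxy)-2-ethynyl-4H-chromen-4-one
Product: 12 5,7-bis(benzyloxy)-2-[4-(5-bromo-2-methoxyphenoxy)phenyl]-4H-chromen-4-one, via cyclohexadiene adduct 11 (not isolated)
Conditions: CoBr2(dppe) (10 mol%), Zn powder (20 mol%), ZnI2 (20 mol%), CH2Cl2, rt; silica plug; then DDQ (1.2 equiv), toluene, rt
Reagents that add atoms: none
Why: Zinc reduces CoBr2(dppe) to a monovalent cobalt species and ZnI2 frees coordination sites; the s-cis diene and the terminal alkyne bind, oxidative coupling joins the alkyne CH (C2') to the diene CH2 next to the oxygen-bearing carbon (C3'), reductive elimination from the cobaltacycle forms C1'–C6' and releases 1,4-cyclohexadiene 11, and DDQ then removes hydride from a doubly allylic CH2 and a proton to give the arene. The closest known reaction type is the cobalt-catalysed neutral Diels–Alder reaction of terminal alkynes with 2-substituted butadienes (2-silyloxybutadiene included) followed by DDQ dehydrogenation; catalysis is chosen because the alkyne is activated only vinylogously through C2=C3–C4=O of the chromone, so a purely thermal cycloaddition would need temperatures at which the enol-ether diene dimerises. Ring B of unit 2 closes as a six-membered carbocycle in an intermolecular (4+2) mode, four carbons coming from the diene (C3'–C6') and two from the alkyne (C1', C2'). No stereocentre is formed, because the only sp3 carbons of 11 are two CH2 groups and both are lost on aromatisation. The step needs the 1,4 (para) rather than the 1,3 (meta) relation between chromone and aryloxy group and needs the alkyne rather than the pyranone C2=C3 bond to react; the bisphosphine ligand sphere is the one that steers 2-substituted dienes and terminal alkynes to the 1,4-isomer, the polarity match (electron-rich enol-ether β-carbon C3' with the electrophilic alkyne terminus) points the same way, and the trisubstituted pyranone C2=C3 bond is not a competent 2π partner. The aryl bromide, the benzyl ethers and the pyranone should be inert to phosphine-ligated low-valent cobalt in CH2Cl2 and to DDQ at room temperature.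

Step 8
Reactants: 12 5,7-bis(benzyloxy)-2-[4-(5-bromo-2-methoxyphenoxy)phenyl]-4H-chromen-4-one; 6 1-[2,4-bis(benzyloxy)-6-hydroxyphenyl]ethanone (1.5 equiv)
Product: 15 5,7-bis(benzyloxy)-2-{4-[5-(5,7-bis(benzyloxy)-4-oxo-4H-chromen-2-yl)-2-methoxyphenoxy]phenyl}-4H-chromen-4-one, via aryl ester 13 (not isolated), via β-diketone 14 (not isolated)
Conditions: Pd(OAc)2 (5 mol%), dppb (7.5 mol%), DBU (3 equiv), CO (10 bar), DMSO, 120 °C; aq. HCl work-up
Reagents that add atoms: carbon monoxide, [C-]#[O+]
Why: Palladium-catalysed carbonylative flavone annulation of an aryl bromide with a 2-hydroxyacetophenone, in which zerovalent palladium inserts into C–Br, CO insertion and phenolysis by 6 give aryl ester 13, DBU drives the Baker–Venkataraman acyl shift to β-diketone 14, and cyclodehydration closes the pyranone of unit 1; the existing flavone, the benzyl ethers and the diaryl ether are inert to these conditions.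

Step 9
Reactants: 15 5,7-bis(benzyloxy)-2-{4-[5-(5,7-bis(benzyloxy)-4-oxo-4H-chromen-2-yl)-2-methoxyphenoxy]phenyl}-4H-chromen-4-one
Product: 16 4'-O-methylochnaflavone
Conditions: H2 (1 atm), 10% Pd/C, THF/MeOH, rt
Reagents that add atoms: none
Why: Catalytic hydrogenolysis cleaves the four benzylic C–O bonds, while the aryl methyl ether, the diaryl ether and the conjugated pyranone double bonds should survive at atmospheric pressure and room temperature.

**Compound list**

1 | 5-bromo-2-methoxyphenol | COc1ccc(Br)cc1O | starting material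
2 | acryloyl chloride | C=CC(=O)Cl | starting material
3 | 5-bromo-2-methoxyphenyl prop-2-enoate | COc1ccc(Br)cc1OC(=O)C=C | intermediate
4 | 4-bromo-2-(buta-1,3-dien-2-yloxy)-1-methoxybenzene | COc1ccc(Br)cc1OC(=C)C=C | intermediate
5 | 1-(2,4,6-trihydroxyphenyl)ethanone | CC(=O)c1c(O)cc(O)cc1O | starting material
6 | 1-[2,4-bis(benzyloxy)-6-hydroxyphenyl]ethanone | CC(=O)c1c(O)cc(OCc2ccccc2)cc1OCc1ccccc1 | intermediate
7 | 1-[2,4-bis(benzyloxy)-6-hydroxyphenyl]butane-1,3-dione | CC(=O)CC(=O)c1c(O)cc(OCc2ccccc2)cc1OCc1ccccc1 | intermediate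
8 | 5,7-bis(benzyloxy)-2-methyl-4H-chromen-4-one | Cc1cc(=O)c2c(OCc3ccccc3)cc(OCc3ccccc3)cc2o1 | intermediate
9 | 5,7-bis(benzyloxy)-4-oxo-4H-chromene-2-carbaldehyde | O=Cc1cc(=O)c2c(OCc3ccccc3)cc(OCc3ccccc3)cc2o1 | intermediate
10 | 5,7-bis(benzyloxy)-2-ethynyl-4H-chromen-4-one | C#Cc1cc(=O)c2c(OCc3ccccc3)cc(OCc3ccccc3)cc2o1 | intermediate
11 | 5,7-bis(benzyloxy)-2-[4-(5-bromo-2-methoxyphenoxy)cyclohexa-1,4-dien-1-yl]-4H-chromen-4-one | COc1ccc(Br)cc1OC1=CCC(c2cc(=O)c3c(OCc4ccccc4)cc(OCc4ccccc4)cc3o2)=CC1 | intermediate
12 | 5,7-bis(benzyloxy)-2-[4-(5-bromo-2-methoxyphenoxy)phenyl]-4H-chromen-4-one | COc1ccc(Br)cc1Oc1ccc(-c2cc(=O)c3c(OCc4ccccc4)cc(OCc4ccccc4)cc3o2)cc1 | intermediate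
13 | 2-acetyl-3,5-bis(benzyloxy)phenyl 3-{4-[5,7-bis(benzyloxy)-4-oxo-4H-chromen-2-yl]phenoxy}-4-methoxybenzoate | COc1ccc(C(=O)Oc2cc(OCc3ccccc3)cc(OCc3ccccc3)c2C(C)=O)cc1Oc1ccc(-c2cc(=O)c3c(OCc4ccccc4)cc(OCc4ccccc4)cc3o2)cc1 | intermediate
14 | 1-[2,4-bis(benzyloxy)-6-hydroxyphenyl]-3-(3-{4-[5,7-bis(benzyloxy)-4-oxo-4H-chromen-2-yl]phenoxy}-4-methoxyphenyl)propane-1,3-dione | COc1ccc(C(=O)CC(=O)c2c(O)cc(OCc3ccccc3)cc2OCc2ccccc2)cc1Oc1ccc(-c2cc(=O)c3c(OCc4ccccc4)cc(OCc4ccccc4)cc3o2)cc1 | intermediate
15 | 5,7-bis(benzyloxy)-2-{4-[5-(5,7-bis(benzyloxy)-4-oxo-4H-chromen-2-yl)-2-methoxyphenoxy]phenyl}-4H-chromen-4-one | COc1ccc(-c2cc(=O)c3c(OCc4ccccc4)cc(OCc4ccccc4)cc3o2)cc1Oc1ccc(-c2cc(=O)c3c(OCc4ccccc4)cc(OCc4ccccc4)cc3o2)cc1 | intermediate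
16 | 4'-O-methylochnaflavone, 5,7-dihydroxy-2-{4-[5-(5,7-dihydroxy-4-oxo-4H-chromen-2-yl)-2-methoxyphenoxy]phenyl}-4H-chromen-4-one | COc1ccc(-c2cc(=O)c3c(O)cc(O)cc3o2)cc1Oc1ccc(-c2cc(=O)c3c(O)cc(O)cc3o2)cc1 | target

**Step count**

Total step count: 9.
Longest linear sequence: 7 steps (steps 3 to 9, from 5 to 16).

**Steps most likely to fail**

1. Step 7. Cobalt-mediated cyclotrimerisation of the ethynylchromone may outrun the cross-cycloaddition. The chromone carbonyl and the ether oxygens may tie up the Lewis-acidic zinc and cobalt species so that turnover stalls. ZnI2 may oligomerise or hydrolyse the enol-ether diene, and the oxidative coupling may leak toward the meta isomer. Fallback: ring B of unit 2 is still made by cycloaddition of diene 4, but with a classical ynoate dienophile, and the pyranone is built afterwards. The fallback sets out from 4 and 6 and returns at 12. Diene 4 is heated with methyl propiolate (toluene, 100 °C, trace BHT) to give methyl 4-(5-bromo-2-methoxyphenoxy)cyclohexa-1,4-diene-1-carboxylate F1. This is dehydrogenated without isolation by DDQ to methyl 4-(5-bromo-2-methoxyphenoxy)benzoate F2. The dilithium salt of 6 (LiN(SiMe3)2, 3.5 equiv, THF, −78 °C to rt) is acylated by F2 in a Claisen condensation to give 1-[2,4-bis(benzyloxy)-6-hydroxyphenyl]-3-[4-(5-bromo-2-methoxyphenoxy)phenyl]propane-1,3-dione F3. Cyclodehydration (cat. TsOH, toluene, 80 °C) then gives 12.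

2. Step 8. Acyl transfer from the acylpalladium species to the hindered, hydrogen-bonded phenol of 6 may be slow, so that proto-debromination or ketone α-arylation competes, and the acyl shift to the diketone may stall at the ester stage. Fallback: carbonylation and C–C bond formation are separated. The fallback sets out from 12 and returns at 14, which is cyclised to 15. Methoxycarbonylation of 12 (Pd(OAc)2, Xantphos, Et3N, MeOH, CO 1 atm, toluene, 80 °C) gives methyl 3-{4-[5,7-bis(benzyloxy)-4-oxo-4H-chromen-2-yl]phenoxy}-4-methoxybenzoate F4. Claisen condensation of F4 with the dilithium salt of 6 (LiN(SiMe3)2, THF, −78 °C to rt) gives β-diketone 14, and cat. TsOH in toluene at 80 °C closes it to 15.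

3. Step 2. The aryl acrylate may polymerise during the prolonged heating, the titanium methylidene may engage the acrylate C=C bond instead of the carbonyl group, and the dienyl ether may hydrolyse on work-up. Fallback: the enol ether is made by elimination instead of carbonyl methylenation. The fallback sets out from 1 and returns at 4. Palladium-catalysed opening of 2-vinyloxirane by phenol 1 (Pd2(dba)3·CHCl3, racemic trans-cyclohexane-1,2-diamine bis(2-diphenylphosphinobenzamide) ligand, CH2Cl2, rt) should deliver the branched ether, racemic 2-(5-bromo-2-methoxyphenoxy)but-3-en-1-ol F5. Appel iodination (I2, PPh3, imidazole, CH2Cl2, 0 °C) gives racemic 4-bromo-2-[(1-iodobut-3-en-2-yl)oxy]-1-methoxybenzene F6. E2 elimination of HI through the allylic, oxygen-bearing C–H (KOtBu, THF, 0 °C) then gives diene 4.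

**Further compounds**

F1 | step 7 | methyl 4-(5-bromo-2-methoxyphenoxy)cyclohexa-1,4-diene-1-carboxylate | COC(=O)C1=CCC(Oc2cc(Br)ccc2OC)=CC1
F2 | step 7 | methyl 4-(5-bromo-2-methoxyphenoxy)benzoate | COC(=O)c1ccc(Oc2cc(Br)ccc2OC)cc1
F3 | step 7 | 1-[2,4-bis(benzyloxy)-6-hydroxyphenyl]-3-[4-(5-bromo-2-methoxyphenoxy)phenyl]propane-1,3-dione | COc1ccc(Br)cc1Oc1ccc(C(=O)CC(=O)c2c(O)cc(OCc3ccccc3)cc2OCc2ccccc2)cc1
F4 | step 8 | methyl 3-{4-[5,7-bis(benzyloxy)-4-oxo-4H-chromen-2-yl]phenoxy}-4-methoxybenzoate | COC(=O)c1ccc(OC)c(Oc2ccc(-c3cc(=O)c4c(OCc5ccccc5)cc(OCc5ccccc5)cc4o3)cc2)c1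
F5 | step 2 | racemic 2-(5-bromo-2-methoxyphenoxy)but-3-en-1-ol | COc1ccc(Br)cc1OC(CO)C=C
F6 | step 2 | racemic 4-bromo-2-[(1-iodobut-3-en-2-yl)oxy]-1-methoxybenzene | COc1ccc(Br)cc1OC(CI)C=C
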